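**Retrosynthetic overview**

- The route rests on one feature: the spiro carbon (chroman C2 = pinane C2') is 1,3 to pinane C4'. A C4' ketone with a C2'=C3' double bond makes the spiro carbon the β-carbon of a bicyclic enone, and the C8a phenol oxygen reaches it through the C3–C4 ethano tether to close the pyran ring (O1, C2, C3, C4, C4a, C8a).
- O1–C2 is therefore disconnected by a retro-oxa-Michael to a phenol tethered to a 4-substituted verbenone-type enone; the arene and the pinane bicycle are bought, and the pyran ring is the only ring formed.
- The enone precursor comes from a vinylogous aldol condensation of (−)-verbenone (at its C4 methyl) with 2-allyloxy-4,6-bis(methoxymethoxy)benzaldehyde, followed by deallylation and hydrogenation of the styryl C=C only.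
- After cyclisation the C4' ketone is removed, and two successive directed ortho-metalations place the isovaleryl carbon at C6 (between the two MOM ethers) and the formyl group at C8; oxidation and MOM cleavage finish the synthesis.

Key step: step 6

Assumption: commercial (1S,5S)-(−)-verbenone is taken at high enantiomeric purity, and carbinol centres that are destroyed later (in 5, 15, 16, 17) are drawn without configuration.

**Step 1**
Reactants: 1 2,4,6-trihydroxybenzaldehyde
Product: 2 2-hydroxy-4,6-bis(methoxymethoxy)benzaldehyde
Conditions: MOMCl (2.1 equiv), i-Pr2NEt, CH2Cl2, 0 °C to rt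
Reagents that add atoms: chloromethyl methyl ether, COCCl
Why: Williamson-type acetal etherification in which the para hydroxyl and one ortho hydroxyl are capped, while the remaining ortho hydroxyl, hydrogen-bonded to the formyl oxygen, should stay free under amine base.

**Step 2**
Reactants: 2 2-hydroxy-4,6-bis(methoxymethoxy)benzaldehyde
Product: 3 2-(allyloxy)-4,6-bis(methoxymethoxy)benzaldehyde
Conditions: allyl bromide, K2CO3, DMF, 50 °C
Reagents that add atoms: allyl bromide, C=CCBr
Why: Williamson etherification of the chelated phenol under carbonate in DMF; allyl is chosen because it survives the hydroxide of step 3 and is later removed without acid or hydrogen.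

**Step 3**
Reactants: 3 2-(allyloxy)-4,6-bis(methoxymethoxy)benzaldehyde; 4 (1S,5S)-(−)-verbenone
Product: 6 (1S,5R)-4-[(E)-2-(2-allyloxy-4,6-bis(methoxymethoxy)phenyl)ethenyl]-6,6-dimethylbicyclo[3.1.1]hept-3-en-2-one, via aldol adduct 5 (not isolated)
Conditions: KOH, MeOH, 60 °C
Reagents that add atoms: none
Why: Vinylogous aldol (Claisen–Schmidt) condensation in which hydroxide can deprotonate only the C4 methyl of verbenone (the other α-position is a bridgehead), the dienolate reacts through its γ-terminus under reversible conditions, and E1cB dehydration should give the conjugated (E)-dienone with both bridgehead centres untouched.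

**Step 4**
Reactants: 6 the allyl-protected (E)-dienone
Product: 7 (1S,5R)-4-[(E)-2-(2-hydroxy-4,6-bis(methoxymethoxy)phenyl)ethenyl]-6,6-dimethylbicyclo[3.1.1]hept-3-en-2-one
Conditions: Pd(PPh3)4 (5 mol%), morpholine, THF, rt, in the dark
Reagents that add atoms: none
Why: Tsuji–Trost-type deallylation in which zerovalent palladium ionises the aryl allyl ether to a π-allyl complex and the phenoxide, and morpholine captures the allyl group, leaving the MOM acetals and the dienone untouched (the E geometry keeps the phenol away from the enone).

**Step 5**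
Reactants: 7 the free-phenol (E)-dienone
Product: 8 (1S,5R)-4-[2-(2-hydroxy-4,6-bis(methoxymethoxy)phenyl)ethyl]-6,6-dimethylbicyclo[3.1.1]hept-3-en-2-one
Conditions: H2 (4 atm), RhCl(PPh3)3 (10 mol%), benzene/EtOH 1:1, 40 °C
Reagents that add atoms: none
Why: Homogeneous hydrogenation with Wilkinson's catalyst discriminates by alkene substitution, so the 1,2-disubstituted styryl C=C should be reduced while the trisubstituted ring C=C, flanked by a bridgehead and shielded by the gem-dimethyl bridge, is left, as in the known reduction of the γ,δ-bond of linear dienones.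

**Step 6**
Reactants: 8 the phenol-tethered enone
Product: 10 5,7-bis(methoxymethoxy)-6',6'-dimethylspiro[chromane-2,2'-bicyclo[3.1.1]heptan]-4'-one (O1 anti to the gem-dimethyl bridge), via potassium enolate 9 (not isolated)
Conditions: K2CO3 (0.3 equiv), MeOH/THF 1:1, 0 °C, then AcOH quench at full conversion
Reagents that add atoms: none
Why: Carbonate generates the C8a phenoxide, which adds to the enone β-carbon (C2') to give enolate 9, and methanol protonates this at C3' to the saturated ketone. The closest known reaction is the base-mediated intramolecular oxa-Michael addition of phenols to β,β-disubstituted enones that gives 2,2-disubstituted chromans. The pyran ring (O1, C2, C3, C4, C4a, C8a) closes in the 6-exo-trig mode, the C2'=C3' bond lying outside the new ring. The spiro stereocentre is controlled by the bicycle: one methyl of the C6' bridge covers one face of C2'–C3', so the oxygen should enter from the face of the methylene bridge C7', as nucleophiles do with verbenone itself, and the tether carbon C3 is pushed to the gem-dimethyl side, which is the arrangement of the target. The step needs kinetic facial selectivity without reversal; low temperature, a catalytic weak base, a protic medium that quenches the enolate at once and an acid quench at full conversion should keep the retro-addition (which requires re-enolisation toward C3') from equilibrating the spiro centre. No cation is generated next to the cyclobutane, so the pinane skeleton should stay intact.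

**Step 7**
Reactants: 10 the spiro ketone
Product: 11 the C4' p-toluenesulfonylhydrazone of 10
Conditions: TsNHNH2, MeOH, 50 °C
Reagents that add atoms: p-toluenesulfonyl hydrazide, Cc1ccc(cc1)S(=O)(=O)NN
Why: Condensation of the ketone with tosylhydrazide under neutral conditions, which should avoid both MOM loss and β-elimination of the aryloxide.

**Step 8**
Reactants: 11 the tosylhydrazone
Product: 13 5,7-bis(methoxymethoxy)-6',6'-dimethylspiro[chromane-2,2'-bicyclo[3.1.1]heptane] (O1 anti to the gem-dimethyl bridge), via diazene 12 (not isolated)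
Conditions: catecholborane, CHCl3, 0 °C to rt; then NaOAc·3H2O, reflux
Reagents that add atoms: none
Why: Kabalka variant of the Caglioti tosylhydrazone reduction, in which catecholborane delivers hydride to the C=N carbon, acetate expels p-toluenesulfinate to give diazene 12, and loss of N2 leaves the C4' methylene under near-neutral conditions that the MOM ethers and the tertiary aryl ether should tolerate.

**Step 9**
Reactants: 13 the deoxygenated bis-MOM spirochroman
Product: 15 6-(1-hydroxy-3-methylbutyl)-5,7-bis(methoxymethoxy)-6',6'-dimethylspiro[chromane-2,2'-bicyclo[3.1.1]heptane], via C6-aryllithium 14 (not isolated)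
Conditions: n-BuLi, TMEDA, THF, 0 °C; then isovaleraldehyde, −78 °C; H2O
Reagents that add atoms: isovaleraldehyde (3-methylbutanal), CC(C)CC=O
Why: Directed ortho-metalation should occur at C6–H, which lies between two chelating MOM ethers (C8–H has one MOM ether and the poorly coordinating ring oxygen), and aryllithium 14 adds to the aldehyde to give a carbinol whose new centre forms as a mixture of no consequence because it is oxidised in step 11.

**Step 10**
Reactants: 15 the C6 carbinol
Product: 17 8-formyl-6-(1-hydroxy-3-methylbutyl)-5,7-bis(methoxymethoxy)-6',6'-dimethylspiro[chromane-2,2'-bicyclo[3.1.1]heptane], via C8-lithio lithium alkoxide 16 (not isolated)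
Conditions: n-BuLi (2.5 equiv), TMEDA, THF, −20 to 0 °C; then DMF; H2O
Reagents that add atoms: N,N-dimethylformamide, CN(C)C=O
Why: Second directed ortho-metalation in which the first equivalent of base masks the alcohol as its lithium alkoxide and the second removes the only remaining ring proton (C8–H, flanked by the C7 MOM ether and O1), followed by formylation of the aryllithium with DMF.

**Step 11**
Reactants: 17 the hydroxy aldehyde
Product: 18 8-formyl-6-(3-methylbutanoyl)-5,7-bis(methoxymethoxy)-6',6'-dimethylspiro[chromane-2,2'-bicyclo[3.1.1]heptane]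
Conditions: Dess–Martin periodinane, CH2Cl2, rt
Reagents that add atoms: none
Why: Dess–Martin oxidation of the secondary benzylic alcohol to the aryl ketone, which should leave the aldehyde, the MOM acetals and the spiro ether untouched.

**Step 12**
Reactants: 18 the bis-MOM keto aldehyde
Product: 19 euglobal G3
Conditions: 3 M aq HCl, THF, 45 °C
Reagents that add atoms: none
Why: Acid hydrolysis of the two MOM acetals, both ortho to carbonyl groups that hydrogen-bond the released phenols, under dilute acid that should not ionise the tertiary spiro ether because its oxygen is deactivated by the acylated arene; no stereocentre is involved.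

**Compound list**

1 | 2,4,6-trihydroxybenzaldehyde | O=Cc1c(O)cc(O)cc1O | starting material
2 | 2-hydroxy-4,6-bis(methoxymethoxy)benzaldehyde | COCOc1cc(O)c(C=O)c(OCOC)c1 | intermediate
3 | 2-(allyloxy)-4,6-bis(methoxymethoxy)benzaldehyde | C=CCOc1cc(OCOC)cc(OCOC)c1C=O | intermediate
4 | (1S,5S)-(−)-verbenone | CC1=CC(=O)[C@H]2C[C@@H]1C2(C)C | starting material
5 | aldol adduct, (1S,5R)-4-[2-(2-allyloxy-4,6-bis(methoxymethoxy)phenyl)-2-hydroxyethyl]-6,6-dimethylbicyclo[3.1.1]hept-3-en-2-one (carbinol epimers) | C=CCOc1cc(OCOC)cc(OCOC)c1C(O)CC1=CC(=O)[C@H]2C[C@@H]1C2(C)C | intermediate (not isolated)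
6 | (1S,5R)-4-[(E)-2-(2-allyloxy-4,6-bis(methoxymethoxy)phenyl)ethenyl]-6,6-dimethylbicyclo[3.1.1]hept-3-en-2-one | C=CCOc1cc(OCOC)cc(OCOC)c1/C=C/C1=CC(=O)[C@H]2C[C@@H]1C2(C)C | intermediate
7 | (1S,5R)-4-[(E)-2-(2-hydroxy-4,6-bis(methoxymethoxy)phenyl)ethenyl]-6,6-dimethylbicyclo[3.1.1]hept-3-en-2-one | COCOc1cc(O)c(/C=C/C2=CC(=O)[C@H]3C[C@@H]2C3(C)C)c(OCOC)c1 | intermediate
8 | (1S,5R)-4-[2-(2-hydroxy-4,6-bis(methoxymethoxy)phenyl)ethyl]-6,6-dimethylbicyclo[3.1.1]hept-3-en-2-one | COCOc1cc(O)c(CCC2=CC(=O)[C@H]3C[C@@H]2C3(C)C)c(OCOC)c1 | intermediate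
9 | potassium C3'–C4' enolate of the spiro ketone | COCOc1cc2c(c(OCOC)c1)CC[C@@]1(C=C([O-])[C@H]3C[C@@H]1C3(C)C)O2.[K+] | intermediate (not isolated)
10 | 5,7-bis(methoxymethoxy)-6',6'-dimethylspiro[chromane-2,2'-bicyclo[3.1.1]heptan]-4'-one, O1 anti to the gem-dimethyl bridge | COCOc1cc2c(c(OCOC)c1)CC[C@@]1(CC(=O)[C@H]3C[C@@H]1C3(C)C)O2 | intermediate
11 | C4' p-toluenesulfonylhydrazone of 10 | COCOc1cc2c(c(OCOC)c1)CC[C@@]1(CC(=NNS(=O)(=O)c4ccc(C)cc4)[C@H]3C[C@@H]1C3(C)C)O2 | intermediate
12 | C4' monoalkyl diazene | COCOc1cc2c(c(OCOC)c1)CC[C@@]1(CC(N=N)[C@H]3C[C@@H]1C3(C)C)O2 | intermediate (not isolated)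
13 | 5,7-bis(methoxymethoxy)-6',6'-dimethylspiro[chromane-2,2'-bicyclo[3.1.1]heptane], O1 anti to the gem-dimethyl bridge | COCOc1cc2c(c(OCOC)c1)CC[C@@]1(CC[C@H]3C[C@@H]1C3(C)C)O2 | intermediate
14 | C6-aryllithium of 13 | [Li]c1c(OCOC)cc2c(c1OCOC)CC[C@@]1(CC[C@H]3C[C@@H]1C3(C)C)O2 | intermediate (not isolated)
15 | 6-(1-hydroxy-3-methylbutyl) derivative of 13 (carbinol epimers) | CC(C)CC(O)c1c(OCOC)cc2c(c1OCOC)CC[C@@]1(CC[C@H]3C[C@@H]1C3(C)C)O2 | intermediate
16 | C8-lithio lithium alkoxide of 15 | CC(C)CC(O[Li])c1c(OCOC)c([Li])c2c(c1OCOC)CC[C@@]1(CC[C@H]3C[C@@H]1C3(C)C)O2 | intermediate (not isolated)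
17 | 8-formyl-6-(1-hydroxy-3-methylbutyl) derivative of 13 (carbinol epimers) | CC(C)CC(O)c1c(OCOC)c(C=O)c2c(c1OCOC)CC[C@@]1(CC[C@H]3C[C@@H]1C3(C)C)O2 | intermediate
18 | 8-formyl-6-(3-methylbutanoyl) derivative of 13 | CC(C)CC(=O)c1c(OCOC)c(C=O)c2c(c1OCOC)CC[C@@]1(CC[C@H]3C[C@@H]1C3(C)C)O2 | intermediate
19 | euglobal G3 | CC(C)CC(=O)c1c(O)c(C=O)c2c(c1O)CC[C@@]1(CC[C@H]3C[C@@H]1C3(C)C)O2 | target

**Step count**

Total: 12 steps. Longest linear sequence: 12 steps, from 2,4,6-trihydroxybenzaldehyde (verbenone enters at step 3).

**Steps most likely to fail**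

1. Step 6 (oxa-Michael closure). The addition may reverse under the basic conditions, which would leave enone unconverted or let the spiro centre equilibrate toward the epimer with oxygen on the gem-dimethyl side. The fallback replaces the conjugate addition by an inverse-demand hetero-Diels–Alder reaction and sets out from compound 2. NaBH4 in MeOH should reduce the aldehyde to 2-(hydroxymethyl)-3,5-bis(methoxymethoxy)phenol F1. Heating F1 with excess commercial (1S,5S)-(−)-β-pinene in toluene at about 150 °C in a sealed tube should expel water to give the ortho-quinone methide 6-methylidene-3,5-bis(methoxymethoxy)cyclohexa-2,4-dien-1-one F2. F2 is trapped in situ by the exocyclic alkene, with oxygen bonding to the disubstituted carbon from the face anti to the gem-dimethyl bridge. The route is rejoined at compound 13, and steps 2 to 8 are bypassed.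

2. Step 5 (selective hydrogenation). Hydrogen uptake at the hindered, donor-substituted styryl alkene may be sluggish, or selectivity may erode with partial saturation of the ring enone. The fallback gives up chemoselection and sets out from compound 7. H2 over Pd/C in EtOAc should saturate both C=C bonds, from the face anti to the gem-dimethyl bridge, to give 4-[2-(2-hydroxy-4,6-bis(methoxymethoxy)phenyl)ethyl]-6,6-dimethylbicyclo[3.1.1]heptan-2-one F3 (side chain syn to the bridge). LiN(SiMe3)2 and Me3SiCl in THF at −78 °C then give the aryl silyl ether / silyl enol ether F4; the enol ether can form only toward C3 because the other α-carbon is a bridgehead. Saegusa–Ito oxidation with Pd(OAc)2 (divalent palladium) in MeCN should restore the C3=C4 double bond, and aqueous work-up frees the phenol. The route is rejoined at compound 8.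

3. Step 8 (deoxygenation). The diazene may collapse through a C4' radical that opens the adjacent cyclobutane, or the hindered hydrazone may suffer β-elimination of the aryloxide instead of reduction. The fallback avoids any radical, cation or carbanion at C4' and sets out from compound 10. NaBH4 in MeOH should give the C4' alcohol F5 (either epimer serves). NaH, CS2 and MeI convert F5 into the S-methyl xanthate F6. Chugaev pyrolysis at about 170 °C should give the C3'=C4' alkene F7 by concerted syn-elimination; only the C3' hydrogens can be lost because C5' is a bridgehead. Diimide, generated from 2-nitrobenzenesulfonyl hydrazide and Et3N, then saturates the disubstituted ring alkene without touching the allylic aryl ether. The route is rejoined at compound 13.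

**Further compounds**

F1 | step 6 | 2-(hydroxymethyl)-3,5-bis(methoxymethoxy)phenol | COCOc1cc(O)c(CO)c(OCOC)c1
F2 | step 6 | 6-methylidene-3,5-bis(methoxymethoxy)cyclohexa-2,4-dien-1-one (ortho-quinone methide) | C=C1C(=O)C=C(OCOC)C=C1OCOC
F3 | step 5 | 4-[2-(2-hydroxy-4,6-bis(methoxymethoxy)phenyl)ethyl]-6,6-dimethylbicyclo[3.1.1]heptan-2-one, side chain syn to the gem-dimethyl bridge | COCOc1cc(O)c(CC[C@@H]2CC(=O)[C@H]3C[C@@H]2C3(C)C)c(OCOC)c1
F4 | step 5 | aryl trimethylsilyl ether / trimethylsilyl enol ether of F3 | COCOc1cc(O[Si](C)(C)C)c(CC[C@@H]2C=C(O[Si](C)(C)C)[C@H]3C[C@@H]2C3(C)C)c(OCOC)c1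
F5 | step 8 | 5,7-bis(methoxymethoxy)-6',6'-dimethylspiro[chromane-2,2'-bicyclo[3.1.1]heptan]-4'-ol | COCOc1cc2c(c(OCOC)c1)CC[C@@]1(CC(O)[C@H]3C[C@@H]1C3(C)C)O2
F6 | step 8 | O-(4'-spirochromanyl) S-methyl xanthate of F5 | COCOc1cc2c(c(OCOC)c1)CC[C@@]1(CC(OC(=S)SC)[C@H]3C[C@@H]1C3(C)C)O2
F7 | step 8 | 5,7-bis(methoxymethoxy)-6',6'-dimethylspiro[chromane-2,2'-bicyclo[3.1.1]hept-3'-ene] | COCOc1cc2c(c(OCOC)c1)CC[C@@]1(C=C[C@H]3C[C@@H]1C3(C)C)O2
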